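Ring A is taken apart into three pieces: a chromium methoxy(1‑silylvinyl)carbene, a terminal aryl ethynyl ether that already carries ring B, and one CO ligand. The benzannulation exploits the substitution pattern of ring A, a hydroquinone with its oxygens para at C1 and C4, the diaryl ether oxygen on C2 and bromine on C5. In one operation it should form C3–C4, C1–C2 and C1–C6, close ring A, install the ether link, deliver the two oxygens differentiated (free C1–OH, C4–OMe) and mark C5 with silicon for ipso‑bromination. The precursors are carbene complex 5 and 2‑bromo‑1‑(ethynyloxy)‑4‑methoxybenzene 10.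

Key step: step 5

Remark: 9 is written as the Z isomer, which should predominate; any E isomer is carried along and converges on 10. The target has no stereocentre, so no configuration has to be set.

Step 1
Reactants: 1 (1‑bromovinyl)trimethylsilane; 2 hexacarbonylchromium Cr(CO)6
Product: 5 pentacarbonyl[methoxy(1‑trimethylsilylvinyl)carbene]chromium, via 1‑lithio‑1‑(trimethylsilyl)ethene 3 (not isolated), via lithium acylpentacarbonylchromate 4 (not isolated)
Conditions: t‑BuLi (2 equiv), Et2O, −78 °C; Cr(CO)6, −78 °C → rt; then Me3OBF4, CH2Cl2, 0 °C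
Reagents that add atoms: trimethyloxonium tetrafluoroborate, C[O+](C)C.F[B-](F)(F)F
Why: Bromine–lithium exchange gives the α‑silylvinyllithium, which adds to a CO ligand, and O‑methylation of the acylate completes a Fischer carbene synthesis; the α‑silyl group should also suppress the polymerisation typical of unsubstituted vinylcarbene complexes.

Step 2
Reactants: 6 2‑bromo‑4‑methoxyphenol
Product: 7 2‑bromo‑1‑(ethenyloxy)‑4‑methoxybenzene
Conditions: 2,4,6‑trivinylcyclotriboroxane·pyridine, Cu(OAc)2 (reoxidised by air), pyridine, CH2Cl2, air, rt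
Reagents that add atoms: 2,4,6‑trivinylcyclotriboroxane–pyridine complex, C=CB1OB(C=C)OB(C=C)O1.c1ccncc1
Why: Copper‑mediated oxidative C–O coupling of the Chan–Lam type transfers a vinyl group from boron to the phenol oxygen at room temperature and leaves the aryl bromide untouched.

Step 3
Reactants: 7 2‑bromo‑1‑(ethenyloxy)‑4‑methoxybenzene
Product: 9 (Z)‑2‑bromo‑1‑(2‑bromoethenyloxy)‑4‑methoxybenzene, via racemic 1,2‑dibromoethyl ether 8 (not isolated)
Conditions: Br2 (1.0 equiv), CH2Cl2, −78 °C; then DBU, −78 °C → rt
Reagents that add atoms: bromine, BrBr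
Why: Electrophilic addition of bromine to the enol ether double bond outpaces ring bromination at −78 °C, and amidine‑induced elimination of the activated α‑bromide gives the 2‑bromovinyl ether, mainly Z, destroying the stereocentre of 8.

Step 4
Reactants: 9 (Z)‑2‑bromo‑1‑(2‑bromoethenyloxy)‑4‑methoxybenzene
Product: 10 2‑bromo‑1‑(ethynyloxy)‑4‑methoxybenzene
Conditions: KOtBu (2.5 equiv), THF, −78 °C → 0 °C; cold aqueous NH4Cl; kept cold in solution and used at once
Reagents that add atoms: none
Why: Anti‑periplanar E2 dehydrobromination of a Z 2‑bromovinyl ether is the classical entry to aryloxyacetylenes, and tert‑butoxide is too weak to metalate or exchange the aryl bromide.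

Step 5
Reactants: 5 pentacarbonyl[methoxy(1‑trimethylsilylvinyl)carbene]chromium; 10 2‑bromo‑1‑(ethynyloxy)‑4‑methoxybenzene
Product: 12 2‑(2‑bromo‑4‑methoxyphenoxy)‑4‑methoxy‑5‑(trimethylsilyl)phenol, via tricarbonylchromium arene complex 11 (not isolated)
Conditions: 5 (1.2 equiv), slow addition of 10, THF, 50 °C, Ar; then air, Et2O, rt
Reagents that add atoms: none
Why: Proposed new method: loss of one CO from the zerovalent‑chromium complex 5 should let alkyne 10 coordinate and insert with its CH carbon bonding to the carbene carbon (C3–C4), CO then inserts to give a chromium‑bound dienylketene (C1–C2), and after ring closure the cyclohexadienone tautomerises to the phenol, held as its Cr(CO)3 complex 11 until air releases 12. The closest known reaction type is the Dötz benzannulation of alkenyl(alkoxy)carbene chromium complexes with terminal alkynes, extended here to an aryl ethynyl ether, a partner class on which it has not been shown. Ring A is closed by a thermal six‑electron electrocyclisation of the dienylketene that forms C1–C6; no stereocentre is created. The step needs a single regiochemical outcome, OAr on C2 next to the CO‑derived C1, and the steric preference of a terminal alkyne and the polarity of the ynol ether (nucleophilic CH carbon, electrophilic carbene carbon) both point that way. It also needs annulation to outrun stalled insertion and ketene–ynol ether cycloaddition, which slow addition of 10 to warm 5 should favour; an insertion product formed without CO loss has the same connectivity and should enter the same ketene pathway on further heating.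

Step 6
Reactants: 12 2‑(2‑bromo‑4‑methoxyphenoxy)‑4‑methoxy‑5‑(trimethylsilyl)phenol
Product: 13 2‑(2‑bromo‑4‑methoxyphenoxy)‑4‑methoxy‑5‑(trimethylsilyl)phenyl 4‑methylbenzenesulfonate
Conditions: TsCl, Et3N, DMAP (cat.), CH2Cl2, 0 °C → rt
Reagents that add atoms: 4‑methylbenzenesulfonyl chloride, Cc1ccc(cc1)S(Cl)(=O)=O
Why: O‑Sulfonylation of the only free phenol turns the C1 oxygen into a deactivating group, so that ring A can no longer be oxidised to a quinone and C6 is shielded from later bromination.

Step 7
Reactants: 13 2‑(2‑bromo‑4‑methoxyphenoxy)‑4‑methoxy‑5‑(trimethylsilyl)phenyl 4‑methylbenzenesulfonate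
Product: 14 5‑bromo‑2‑(2‑bromo‑4‑methoxyphenoxy)‑4‑methoxyphenyl 4‑methylbenzenesulfonate
Conditions: Br2 (1.0 equiv), CH2Cl2, −78 °C → 0 °C
Reagents that add atoms: bromine, BrBr
Why: Ipso‑bromodesilylation (electrophilic aromatic ipso substitution) should be faster than any C–H bromination, because C5 is ortho to OMe and para to OAr and the arenium ion is stabilised by the β‑silicon.

Step 8
Reactants: 14 5‑bromo‑2‑(2‑bromo‑4‑methoxyphenoxy)‑4‑methoxyphenyl 4‑methylbenzenesulfonate
Product: 15 5‑bromo‑2‑(2‑bromo‑4‑hydroxyphenoxy)‑4‑hydroxyphenyl 4‑methylbenzenesulfonate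
Conditions: BBr3 (5 equiv), CH2Cl2, −78 °C → rt; then H2O, 0 °C
Reagents that add atoms: none
Why: Lewis‑acid cleavage of both aryl methyl ethers by BBr3 spares the aryl sulfonate, the diaryl ether and the aryl bromides, and it is run only after silicon has left, since BBr3 would attack an aryl–silicon bond.

Step 9
Reactants: 15 5‑bromo‑2‑(2‑bromo‑4‑hydroxyphenoxy)‑4‑hydroxyphenyl 4‑methylbenzenesulfonate
Product: 16 3,5‑dibromo‑4‑hydroxy‑2‑(2,3,5‑tribromo‑4‑hydroxyphenoxy)phenyl 4‑methylbenzenesulfonate
Conditions: Br2 (3.1 equiv), AcOH, rt; aqueous Na2S2O3 work‑up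
Reagents that add atoms: bromine, BrBr
Why: Electrophilic aromatic bromination goes ortho to the free phenols, and the only open ortho positions are C3 on ring A and C3' and C5' on ring B, while C6 (next to the sulfonate) and C6' (next to the ether oxygen only) are far less activated.

Step 10
Reactants: 16 3,5‑dibromo‑4‑hydroxy‑2‑(2,3,5‑tribromo‑4‑hydroxyphenoxy)phenyl 4‑methylbenzenesulfonate
Product: 17 3,5‑dibromo‑2‑(2,3,5‑tribromo‑4‑hydroxyphenoxy)benzene‑1,4‑diol (CNP0084224.0)
Conditions: KOH, H2O/1,4‑dioxane (degassed), 80 °C, Ar; then aqueous HCl, Na2S2O4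
Reagents that add atoms: none
Why: Hydroxide attacks sulfur and releases the C1 phenoxide (sulfonate ester saponification); working without methanol avoids methyl tosylate, and exclusion of air with a dithionite work‑up keeps the hydroquinone ring A reduced.

Compound list
1 | (1‑bromovinyl)trimethylsilane | C=C(Br)[Si](C)(C)C | starting material
2 | hexacarbonylchromium Cr(CO)6 | O=C=[Cr](=C=O)(=C=O)(=C=O)(=C=O)=C=O | starting material
3 | 1‑lithio‑1‑(trimethylsilyl)ethene | [Li]C(=C)[Si](C)(C)C | intermediate
4 | lithium acylpentacarbonylchromate, lithium pentacarbonyl[1‑oxido‑2‑(trimethylsilyl)prop‑2‑enylidene]chromate | [Li+].[O-]C(C(=C)[Si](C)(C)C)=[Cr](=C=O)(=C=O)(=C=O)(=C=O)=C=O | intermediate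
5 | pentacarbonyl[methoxy(1‑trimethylsilylvinyl)carbene]chromium | O=C=[Cr](=C=O)(=C=O)(=C=O)(=C=O)=C(OC)C(=C)[Si](C)(C)C | intermediate
6 | 2‑bromo‑4‑methoxyphenol | COc1ccc(O)c(Br)c1 | starting material
7 | 2‑bromo‑1‑(ethenyloxy)‑4‑methoxybenzene | C=COc1ccc(OC)cc1Br | intermediate
8 | 2‑bromo‑1‑(1,2‑dibromoethoxy)‑4‑methoxybenzene, racemic | BrCC(Br)Oc1ccc(OC)cc1Br | intermediate
9 | (Z)‑2‑bromo‑1‑(2‑bromoethenyloxy)‑4‑methoxybenzene | Br/C=C\Oc1ccc(OC)cc1Br | intermediate
10 | 2‑bromo‑1‑(ethynyloxy)‑4‑methoxybenzene | C#COc1ccc(OC)cc1Br | intermediate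
11 | tricarbonylchromium complex of 12, ring A bound η6 to zerovalent chromium (the π bond is written as a dot) | O=C=[Cr](=C=O)=C=O.Oc1cc([Si](C)(C)C)c(OC)cc1Oc1ccc(OC)cc1Br | intermediate
12 | 2‑(2‑bromo‑4‑methoxyphenoxy)‑4‑methoxy‑5‑(trimethylsilyl)phenol | Oc1cc([Si](C)(C)C)c(OC)cc1Oc1ccc(OC)cc1Br | intermediate
13 | 2‑(2‑bromo‑4‑methoxyphenoxy)‑4‑methoxy‑5‑(trimethylsilyl)phenyl 4‑methylbenzenesulfonate | Cc1ccc(cc1)S(=O)(=O)Oc1cc([Si](C)(C)C)c(OC)cc1Oc1ccc(OC)cc1Br | intermediate
14 | 5‑bromo‑2‑(2‑bromo‑4‑methoxyphenoxy)‑4‑methoxyphenyl 4‑methylbenzenesulfonate | Cc1ccc(cc1)S(=O)(=O)Oc1cc(Br)c(OC)cc1Oc1ccc(OC)cc1Br | intermediate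
15 | 5‑bromo‑2‑(2‑bromo‑4‑hydroxyphenoxy)‑4‑hydroxyphenyl 4‑methylbenzenesulfonate | Cc1ccc(cc1)S(=O)(=O)Oc1cc(Br)c(O)cc1Oc1ccc(O)cc1Br | intermediate
16 | 3,5‑dibromo‑4‑hydroxy‑2‑(2,3,5‑tribromo‑4‑hydroxyphenoxy)phenyl 4‑methylbenzenesulfonate | Cc1ccc(cc1)S(=O)(=O)Oc1cc(Br)c(O)c(Br)c1Oc1cc(Br)c(O)c(Br)c1Br | intermediate
17 | 3,5‑dibromo‑2‑(2,3,5‑tribromo‑4‑hydroxyphenoxy)benzene‑1,4‑diol (CNP0084224.0) | Oc1cc(Br)c(O)c(Br)c1Oc1cc(Br)c(O)c(Br)c1Br | target

Total step count: 10. Longest linear sequence: 9 steps (6 → 7 → 9 → 10 → 12 → 13 → 14 → 15 → 16 → 17); the carbene complex is made in one step on the side.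

Steps most likely to fail

1. Step 5 (Proposed new method). The electron‑rich alkyne may insert into the carbene without CO loss and rest there as a stabilised aryloxy dienylcarbene complex. It may also be used up by cycloaddition with the ketene intermediate or by oligomerisation before annulation. Fallback (known chemistry): the diaryl ether is made by nucleophilic aromatic substitution and ring A is bought rather than built. The fallback sets out from 6. With 5‑bromo‑2‑fluoro‑4‑methoxybenzaldehyde (K2CO3, DMA, 120 °C) it should give 5‑bromo‑2‑(2‑bromo‑4‑methoxyphenoxy)‑4‑methoxybenzaldehyde F1. Baeyer–Villiger oxidation (mCPBA, CH2Cl2) of this electron‑rich aldehyde should give 5‑bromo‑2‑(2‑bromo‑4‑methoxyphenoxy)‑4‑methoxyphenyl formate F2, and methanolysis (K2CO3, MeOH) should free 5‑bromo‑2‑(2‑bromo‑4‑methoxyphenoxy)‑4‑methoxyphenol F3. Tosylation (TsCl, Et3N, DMAP) then rejoins the route at 14.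

2. Step 4. The second dehydrobromination may be slow for the E isomer, tert‑butoxide may add across the ynol ether, and the terminal ynol ether may polymerise on concentration. Fallback: the triple bond is made from an aldehyde, avoiding both alkoxide and vinyl halide. The fallback sets out from 6. O‑Alkylation with 2‑bromo‑1,1‑diethoxyethane (K2CO3, DMF, 100 °C) should give 2‑bromo‑1‑(2,2‑diethoxyethoxy)‑4‑methoxybenzene F4, and acetal hydrolysis (aqueous HCl, THF) should give 2‑(2‑bromo‑4‑methoxyphenoxy)acetaldehyde F5. One‑pot enol nonaflation and elimination (nonafluorobutanesulfonyl fluoride, neutral phosphazene base, DMF, −20 °C → rt) converts CH2–CHO into C≡CH and rejoins the route at 10.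

3. Step 9. Bromination may stall at the crowded C3 and C3' positions. When forced with excess bromine it may spill onto C6', or oxidise the 4‑aryloxyphenol ring B with loss of the ether link. Fallback: free bromine is replaced by amine‑bound bromine. The fallback sets out from 15. Br2 is premixed with t‑BuNH2 in toluene at −78 °C to form N‑bromo‑tert‑butylamine, which passes bromine on within a hydrogen‑bonded phenol–amine pair. It can therefore reach only carbons ortho to a free OH, with no free Br2 or HBr in solution. The fallback comes back at 16 and makes no new compound (F0).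

Further compounds
F1 | step 5 | 5‑bromo‑2‑(2‑bromo‑4‑methoxyphenoxy)‑4‑methoxybenzaldehyde | O=Cc1cc(Br)c(OC)cc1Oc1ccc(OC)cc1Br
F2 | step 5 | 5‑bromo‑2‑(2‑bromo‑4‑methoxyphenoxy)‑4‑methoxyphenyl formate | O=COc1cc(Br)c(OC)cc1Oc1ccc(OC)cc1Br
F3 | step 5 | 5‑bromo‑2‑(2‑bromo‑4‑methoxyphenoxy)‑4‑methoxyphenol | Oc1cc(Br)c(OC)cc1Oc1ccc(OC)cc1Br
F4 | step 4 | 2‑bromo‑1‑(2,2‑diethoxyethoxy)‑4‑methoxybenzene | CCOC(OCC)COc1ccc(OC)cc1Br
F5 | step 4 | 2‑(2‑bromo‑4‑methoxyphenoxy)acetaldehyde | O=CCOc1ccc(OC)cc1Br
F0 | step 9 | none | none
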